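(The numbers of this flask come from no measurement; the result is computed.)

We start from the constants and turn them into a time at the charged amounts.

starting material 0.50 mM; partner 0.800 equiv (fed, over 2.0 s); time 5.0 min

    partner + target → over-reaction product (k1 = 900 /M/s)
    starting material + partner → isomer of the product (k2 = 130 /M/s)
    starting material + partner → target (k3 = 330 /M/s)

* the state of affairs at 5.0 min: stopped, and by what, or still going (it is still moving / all of the starting material has reacted / the partner has run out first)
* how much target there is at 5.0 min, in percent of the starting material charged
* how much over-reaction product there is at 5.0 min, in percent of the starting material charged
* how much isomer of the product there is at 5.0 min, in percent of the starting material charged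

- the reaction counts as stopped when no species that holds the starting material changes by six tenths of a point or more over the second half of the time
- run time (flask): 5.0 min

Does the clock matter? At the charged starting material, the two steps that use starting material give a partner molecule a lifetime of about 4.35 s, far less than the 5.0 min allowed. With 0.800 equiv, less than one equivalent, we expect the partner to be the limiting reagent.

Who gets the partner? It stands in every rate, so it cancels from every ratio of rates. Of the starting material that reacts, a share f = 0.717 first becomes target and the rest becomes isomer of the product. We carry the selectivity factor s, how much faster a given fraction of target takes partner than the same fraction of starting material: 1.96.

Where does it stop? Let a be the fraction of starting material left, r the fraction reacted and p the fraction of target. Integrating once gives p = g·(a − a^s), with g = f/(s − 1) = 0.750. Partner spent per starting material charged is r + f·r − p. At a = 0.5 that is 0.677, and at a = 0.333 it is 0.982. Interpolating to the charge gives a = 43.3%, so we expect 17.9% target, 22.8% over-reaction product and 16.0% isomer of the product.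

The forecast says the partner has run out first, with 17.9% target, 23% over-reaction product and 16.1% isomer of the product, holding that “the product split depends only on how far the starting material has gone”. Its over-reaction product and its isomer of the product stand a little higher than ours.

The simulation's verdict is that the partner has run out first, with 0% of the partner and 43% of the starting material left, and 17.9% target, 23.0% over-reaction product and 16.1% isomer of the product.

At 0.0571 min the partner went into target 1.8 times as fast as into over-reaction product; that ratio is (f/s)·a/p, and with the amounts that stand at 5.00 min, when 0% of the partner is left, the same expression gives 0.883, below one. In a neighbour flask with 1.40 equiv of partner, 13.5% of the starting material stays, the curve with s gives 8.64% target at that point, and that flask holds 8.61%.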